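## Structural features

The target joins a 2'-hydroxy-4,4'-dimethoxychalcone to an aristolane-type sesquiterpene, whose carbons are numbered C1–C11 here. Ring A (C1, C2, C3, C4, C5, C10) and ring B (C5, C6, C7, C8, C9, C10) form a cis-fused decalin. It carries a secondary methyl at C4, an angular methyl at C5, the vicinal diketone C8/C9 and a gem-dimethylcyclopropane (C6, C7, C11) fused to ring B. The arene is bound twice, by the C1–aryl bond and the C10–O–aryl ether, so a 2,3-dihydrobenzofuran is cis-fused to ring A along C1–C10; the ring oxygen and the free phenol flank the cinnamoyl carbonyl and the methoxy group is para to it. Six stereocentres are contiguous (C1, C10, C5, C4, C6, C7): the C4 methyl, C5 methyl, C10 oxygen and C1 aryl bond lie on one face of ring A, ring B on the other, and the CMe2 bridge is anti to the C5 methyl. Fragile groups are the non-enolisable 1,2-dione (hydroxide), the gem-dimethylcyclopropyl ketone (strong acid), the C10 aryl ether, which is β to the C8 carbonyl and can leave by E1cB while C9 bears hydrogen, and the 2'-hydroxychalcone (hydrogenation, flavanone closure, oxidants such as SeO2). The real difficulty is the pair of adjacent fully substituted carbons C5 and C10 with four further stereocentres around them, and the face of the cyclopropane. The key step uses the fact that ring B holds the intact cyclopropane between C5 and the acyl carbon C8 and ends at the oxygen-bearing C10: cutting C5–C6 and C9–C10 leaves an acylcyclopropene (strained acceptor C6=C7, aldol donor C9) and the enol of a ring A 1,2-dione (nucleophilic C5, electrophilic C10).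

## Logic of the disconnections

29 ⇒ 28 ⇒ 27 ⇒ 26. The phenol O–CH2OCH3 bond, the C9 carbonyl and the C9–O–benzyl bond are traced back in turn. The dione and the free phenol are the most sensitive groups and are revealed last. C9 carries its oxygen from the start, so no C–H oxidation is needed beside a chalcone. The forward steps must be three mild, orthogonal operations: oxidative ether cleavage, alcohol oxidation, mild acid.

26 ⇒ 23 + 24. The Cα=Cβ bond of the enone is cut by a retro-aldol condensation. This removes the alkene that could not survive the hydrogenation and leaves a methyl ketone. The forward step must enolise only the aryl methyl ketone and must not eliminate the C10 aryl ether.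

23 ⇒ 22. The C1–H and C2–H bonds are removed. C1 becomes sp2, so the C1–aryl bond can come from a cross-coupling. The forward hydrogenation must deliver hydrogen to the face of C1=C2 that carries ring B.

22 ⇒ 20 (through 21). The C10–O–aryl bond is cut at an aryl fluoride ortho to the acetyl group. This opens the dihydrobenzofuran to a tertiary alcohol and an aryl-substituted alkene. The forward alkoxide must close the five-membered ring faster than it cleaves C9–C10 by retro-aldol.

20 ⇒ 19 + 4. The C1–aryl bond is cut between an alkenyl triflate and an aryl boronate. This separates the whole arene and makes the route convergent. The forward coupling joins a hindered triflate with a doubly ortho-substituted boronate.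

19 ⇒ 18 ⇒ 17. The C1–OTf bond goes back to the C1 ketone and the O–Si bond to the C10 hydroxyl. The silyl ether removes the retro-aldol and α-ketol pathways from the basic steps. The forward enolisation must touch C2 only, which the hindered, oxygen-bearing C9 ensures.

17 ⇒ 7 + 15. The C5–C6 and C9–C10 bonds are cut, the key disconnection. One ring, two skeletal bonds and four stereocentres fall away, leaving a monocyclic enol and an achiral cyclopropene. The acyl carbon C9 of 15 carries a 4-methoxybenzyl ether as a spectator, so the later C9 carbonyl needs only an alcohol oxidation. The forward step must add through carbon, pair the right faces and close the aldol onto C10.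

15 ⇒ 13 + 9; 13 ⇒ 11 ⇒ 10; 9 ⇒ 8. The C7–C8 acyl bond is cut at the vinylic carbon of the cyclopropene, and the three-membered ring is traced to a vinylcarbene from a tosylhydrazone. The forward lithiation must deprotonate and not add to the strained alkene.

7 ⇒ 6 ⇒ 5. The C1 oxygen is removed (α-oxidation of a ketone) and then the C4–CH3 bond (conjugate addition). The conjugate addition is the only source of absolute configuration in the route, so it must be highly enantioselective.

4 ⇒ 3 ⇒ 2 ⇒ 1. The C–B bond, the O–CH2OCH3 bond and one C–O bond are traced back to a symmetric difluoroarene. The phenol oxygen is put in on the simple arene, so no fluoride exchange is needed on a base-sensitive late intermediate. The borylation must choose the C–H next to fluorine.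

## Other disconnections considered

Alternative 1: The cut is at O–C10 and C5–C10 of the dihydrobenzofuran A2, with O–C3 re-formed, which leads back to the cis-2,4-disubstituted chroman diazo ester A1. In the forward step Cu(hfacac)2 or Rh2(OAc)4 would turn the diazo group at C10 into a carbenoid. The chroman oxygen would capture it, and the bridged oxonium ylide would shift [2,3] to contract the chroman and close ring A.
- In its favour: the reaction class is precedented, the step makes both fully substituted carbons C5 and C10 in one concerted event, and the arene, the C10–O bond and the C1 stereocentre are present from the start.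
- Against it here: the migrating terminus C5 is fully substituted; its configuration depends on a stereodefined tetrasubstituted diene in A1; and the carbenoid can also undergo a [1,2]-shift, cyclopropanate the diene or insert into C–H bonds. After A2, ring B, the cyclopropane (with the same open question of its face) and the C4 stereocentre (hydrogenation of C3=C4) are still to be made.
- Comparison: A2 is better than the chosen plan in having the C10–O–aryl bond and C1 fixed early, with no alkoxide ring closure under retro-aldol threat and no late hydrogenation, and in resting on a known reaction class. The chosen plan is better in step economy, since its key step delivers ring B with the cyclopropane and four stereocentres at once.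

Alternative 2: The cut is at C7–C8 and C6–C11 of the cyclopropyl ketone A4, with C8–C11 restored, which leads back to the 2,2-dimethylcyclohept-3-enone A3. In the forward step, acetone-sensitised irradiation would trigger an oxa-di-π-methane 1,2-acyl shift that contracts the seven-membered ring to ring B and closes the cyclopropane.
- In its favour: the cyclopropane is made without carbene or diazo reagents under neutral conditions, the reaction class is well known for β,γ-enones with a quaternary α-carbon, and A4 needs no protecting group.
- Against it here: A3 contains an ortho-hydroxyaryl ketone, which absorbs the light and can quench the sensitiser, and the singlet 1,3-acyl shift and α-cleavage compete. The cyclopropane face depends on the conformation of the seven-membered ring and is not secured. The hard part, C5/C10 with the dihydrobenzofuran, is only moved into the synthesis of A3, which also needs a seven-membered ring. A4 also still needs a C–H oxidation at C9 beside the free phenol.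
- Comparison: this alternative is the equal of the chosen plan in the uncertainty about the cyclopropane face. It is better in the absence of basic steps after ring B exists and in resting on a known reaction class. The chosen plan is better in the access to the key-step precursor and in step economy.

Alternative 3: The cut is at C5–C10 of the ketone A6, which leads back to the 2,3-disubstituted 3-acylbenzofuran A5. In the forward step Fe(acac)3 and PhSiH3 would transfer a hydrogen atom to the 1,1-disubstituted alkene. The tertiary C5 radical would add to C10 of the acylbenzofuran, and the C1 radical would be reduced and protonated to the cis-fused dihydrobenzofuran.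
- In its favour: radical conjugate addition is a known and mild way to join two fully substituted carbons, A5 is flat and easy to assemble, and the C10–O and C1–aryl bonds exist from the start.
- Against it here: the planar C5 radical carries a methyl and a silyloxymethyl group of similar size, so C5 is weakly controlled by C4. After A6, ring B must be closed by an aldol between the unmasked methyl ketone and a C6 aldehyde. The cyclopropane must then be added to a cis-fused enone from its more shielded face, the C2 carbonyl removed and C9 oxidised.
- Comparison: this alternative is better than the chosen plan for the C5–C10 bond itself and for avoiding the alkoxide ring closure, and its key step is precedented. It is weaker at C5 and, like the chosen plan, has no secured solution for the cyclopropane face. It is clearly longer, since its key step makes one ring and one C–C bond against one ring, two bonds and the cyclopropane array in the chosen plan.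

Key step: step 10

Assumptions on the chemistry:
- The aldol closure of step 10 may give either configuration at C9. This centre becomes a carbonyl in step 18, so 17–23 and 25–27 are written without a descriptor at C9 (the carbinol carbon of 25 likewise).
- Ketone 6 is a mixture at C2, which becomes sp2 in step 5. C4 of 7 is R and is carried unchanged into 29.

## Route

Step 1
Reactants: 1 1-(2,6-difluoro-4-methoxyphenyl)ethan-1-one
Product: 2 1-(2-fluoro-6-hydroxy-4-methoxyphenyl)ethan-1-one
Conditions: KOH (2.5 equiv), DMSO/H2O (4:1), 60 °C; aq. HCl
Reagents that add atoms: potassium hydroxide, [K+].[OH-]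
Why: Nucleophilic aromatic substitution of a fluoride ortho to the acetyl group by hydroxide; the two fluorides are equivalent and the phenoxide formed deactivates the ring, so only one should be exchanged.

Step 2
Reactants: 2 1-(2-fluoro-6-hydroxy-4-methoxyphenyl)ethan-1-one
Product: 3 1-[2-fluoro-4-methoxy-6-(methoxymethoxy)phenyl]ethan-1-one
Conditions: MOMCl, iPr2NEt, CH2Cl2, 0 °C to rt
Reagents that add atoms: chloromethyl methyl ether, COCCl
Why: O-alkylation of the phenol to its methoxymethyl acetal; the ether keeps the ring neutral so that the remaining fluoride stays reactive in step 14 and the phenol is masked until the last step.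

Step 3
Reactants: 3 1-[2-fluoro-4-methoxy-6-(methoxymethoxy)phenyl]ethan-1-one
Product: 4 1-[2-fluoro-4-methoxy-6-(methoxymethoxy)-3-(4,4,5,5-tetramethyl-1,3,2-dioxaborolan-2-yl)phenyl]ethan-1-one
Conditions: [Ir(OMe)(cod)]2 (2.5 mol %), 3,4,7,8-tetramethyl-1,10-phenanthroline (5 mol %), B2pin2 (1.1 equiv), THF, 80 °C
Reagents that add atoms: bis(pinacolato)diboron, CC1(C)OB(OC1(C)C)B1OC(C)(C)C(C)(C)O1
Why: Iridium-catalysed aromatic C–H borylation; only two ring C–H bonds exist, and the one between F and OMe should react before the one between the bulkier OCH2OCH3 and OMe because fluorine is the smallest ortho substituent and activates the adjacent C–H bond.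

Step 4
Reactants: 5 2-methylcyclohex-2-en-1-one
Product: 6 (3R)-2,3-dimethylcyclohexan-1-one (mixture at C2)
Conditions: AlMe3 (1.4 equiv), Cu(OTf)2 (2 mol %), BINOL-derived N,N-bis(1-phenylethyl)phosphoramidite (4 mol %, antipode that gives 3R), Et2O, −30 °C; aq. NH4Cl
Reagents that add atoms: trimethylaluminium, C[Al](C)C
Why: Copper-catalysed asymmetric conjugate addition of a methyl group to an α-substituted cyclic enone; the chiral ligand sets the new centre (C4 of the target) as R, and C2 is left unset because it becomes sp2 in step 5.

Step 5
Reactants: 6 (3R)-2,3-dimethylcyclohexan-1-one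
Product: 7 (4R)-2-hydroxy-3,4-dimethylcyclohex-2-en-1-one, the enol of (4R)-3,4-dimethylcyclohexane-1,2-dione
Conditions: SeO2 (1.2 equiv), 1,4-dioxane/H2O (20:1), 90 °C
Reagents that add atoms: selenium dioxide, O=[Se]=O
Why: Riley oxidation of the α-methylene group, as in the conversion of 2-alkylcyclohexanones into 3-alkylcyclohexane-1,2-diones; the dione should rest as the more substituted hydrogen-bonded enol, and C4 is never α to a carbonyl and keeps its configuration.

Step 6
Reactants: 8 2-chloro-N-methoxy-N-methylacetamide
Product: 9 N-methoxy-2-[(4-methoxybenzyl)oxy]-N-methylacetamide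
Conditions: 4-methoxybenzyl alcohol, NaH, THF, 0 °C to rt
Reagents that add atoms: 4-methoxybenzyl alcohol, COc1ccc(CO)cc1
Why: Williamson ether synthesis at the activated primary chloride; the N-methoxy-N-methylamide resists attack by the alkoxide.

Step 7
Reactants: 10 3-methylbut-2-enal
Product: 11 3-methylbut-2-enal (E)-4-methylbenzenesulfonylhydrazone
Conditions: TsNHNH2, MeOH, rt
Reagents that add atoms: 4-methylbenzenesulfonohydrazide, Cc1ccc(cc1)S(=O)(=O)NN
Why: Condensation of the aldehyde with the sulfonyl hydrazide to the crystalline hydrazone.

Step 8
Reactants: 11 3-methylbut-2-enal (E)-4-methylbenzenesulfonylhydrazone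
Product: 13 3,3-dimethylcyclopropene, via 1-diazo-3-methylbut-2-ene 12 (not isolated)
Conditions: NaOMe (1.05 equiv), diglyme, 150–160 °C, volatile product distilled into a −78 °C trap
Reagents that add atoms: none
Why: Bamford–Stevens reaction: the hydrazone salt loses sulfinate to the vinyl diazoalkane, loss of N2 gives the vinylcarbene and this closes to the cyclopropene, a known route to 3,3-dialkylcyclopropenes.

Step 9
Reactants: 13 3,3-dimethylcyclopropene; 9 N-methoxy-2-[(4-methoxybenzyl)oxy]-N-methylacetamide
Product: 15 1-(3,3-dimethylcycloprop-1-en-1-yl)-2-[(4-methoxybenzyl)oxy]ethan-1-one, via 1-lithio-3,3-dimethylcyclopropene 14 (not isolated)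
Conditions: LiN(iPr)2, THF, −78 °C; then 9, −78 to −20 °C; aq. NH4Cl; product kept cold in solution
Reagents that add atoms: none
Why: The vinylic C–H bond of the cyclopropene is acidic enough for lithiation by an amide base, which cannot add to the strained alkene; acylation with the N-methoxy-N-methylamide stops at the ketone through the chelated tetrahedral intermediate.

Step 10
Reactants: 7 (4R)-2-hydroxy-3,4-dimethylcyclohex-2-en-1-one; 15 1-(3,3-dimethylcycloprop-1-en-1-yl)-2-[(4-methoxybenzyl)oxy]ethan-1-one
Product: 17 cis-fused ring A/ring B ketol (C10 hydroxyl cis to the C5 methyl; C1 and C8 ketones; C9 4-methoxybenzyl ether; C4 and C5 methyls cis; cyclopropane CMe2 anti to the C5 methyl), via Michael adduct 16 (not isolated)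
Conditions: Et3N (0.2 equiv), toluene, −20 °C to rt; then DBU (0.3 equiv), rt
Reagents that add atoms: none
Why: Proposed new method: the tertiary amine turns enol 7 into its hydrogen-bonded enolate, whose C5 adds to the unsubstituted carbon C6 of the strained C6=C7 bond of 15 with release of ring strain; the cyclopropyl enolate is protonated at C7 to give 16, and DBU then enolises the C8 ketone toward C9, which adds to the adjacent C10 carbonyl of the 1,2-dione. The closest known reaction types are the amine-mediated Michael–aldol (Robinson-type) annulations of cyclic 1,2-diones with enones and enals and the strain-driven conjugate additions of nucleophiles to cyclopropenyl esters and ketones. Ring B closes by a six-membered intramolecular aldol addition (6-enolexo-exo-trig) in which the cyclopropane is carried in intact. C5 is controlled by C4: the C4 methyl is pseudoaxial to avoid allylic strain with the C5 methyl and 15 approaches from the opposite face, so the two methyls end cis, as in alkylations of 2,3-dimethylcyclohexanone enolates. C6 is controlled only by the pairing of the enolate face with one of the two enantiotopic faces of 15; in an open, non-chelated transition state the small C5 methyl should lie over the three-membered ring, the branched C4 beside the acyl group and the flat C10 beside CMe2, which places CMe2 anti to the C5 methyl. C7 is set by protonation anti to the new C5 substituent, giving the cis-cyclopropane, the only isomer whose chain reaches C10; C10 is set by the tether, which reaches the carbonyl only from the face of the C5–C6 bond and so gives the cis-fused ketol with hydroxyl cis to the C5 methyl; C9 forms as either epimer and is a carbonyl at the end. The step needs C- rather than O-addition of the ambident enolate (favoured by the soft tetrasubstituted carbon, the nonpolar solvent and the absence of a metal counter-ion), attack at C10 rather than C1 (only C10 gives a six-membered ring) and a base that does not itself add to 15 (tertiary amines only).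

Step 11
Reactants: 17 cis-fused ring A/ring B ketol
Product: 18 C10 triethylsilyl ether of 17
Conditions: TESOTf (1.3 equiv), 2,6-lutidine, CH2Cl2, −78 to 0 °C
Reagents that add atoms: triethylsilyl trifluoromethanesulfonate, CC[Si](CC)(CC)OS(=O)(=O)C(F)(F)F
Why: Silylation of the hindered tertiary alcohol by a silyl triflate; masking the aldol hydroxyl removes retro-aldol cleavage of C9–C10 and α-ketol rearrangement from the basic steps 12 and 13.

Step 12
Reactants: 18 C10 triethylsilyl ether of 17
Product: 19 C1 enol triflate (C1=C2) of 18
Conditions: KN(SiMe3)2 (1.2 equiv), THF, −78 °C; then PhNTf2, −78 to 0 °C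
Reagents that add atoms: N-phenylbis(trifluoromethanesulfonimide), O=S(=O)(N(c1ccccc1)S(=O)(=O)C(F)(F)F)C(F)(F)F
Why: Kinetic enolate formation and O-sulfonylation to the enol triflate; the C1 ketone can enolise only toward C2, and the C8 ketone offers only the hindered C9–H between the quaternary C10 and the benzyl ether and the cyclopropyl C7–H, so deprotonation should occur at C2.

Step 13
Reactants: 19 C1 enol triflate; 4 1-[2-fluoro-4-methoxy-6-(methoxymethoxy)-3-(4,4,5,5-tetramethyl-1,3,2-dioxaborolan-2-yl)phenyl]ethan-1-one
Product: 20 C1-aryl alkene: 19 with the triflate replaced by the 3-acetyl-2-fluoro-6-methoxy-4-(methoxymethoxy)phenyl group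
Conditions: Pd(OAc)2 (5 mol %), SPhos (10 mol %), K3PO4 (3 equiv), THF/H2O (10:1), 50 °C
Reagents that add atoms: none
Why: Suzuki–Miyaura coupling of an alkenyl triflate with an aryl boronate; the bulky biaryl phosphine serves the doubly ortho-substituted boronate and the hindered triflate at mild temperature, which limits protodeboronation, and the silyl ether, the ketones and the aryl fluoride are not touched.

Step 14
Reactants: 20 C1-aryl alkene with C10 silyl ether
Product: 22 cyclised tetracycle (C10–O–aryl bond closed to the 2,3-dihydrobenzofuran; C1=C2 alkene; acetyl ortho to the ring oxygen), via C10 alkoxide 21 (not isolated)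
Conditions: TBAF (1.2 equiv), THF, 0 °C to rt
Reagents that add atoms: none
Why: Fluoride cleaves the Si–O bond and the tertiary alkoxide attacks the neighbouring C–F carbon, activated by the ortho acetyl group, in a five-membered intramolecular nucleophilic aromatic substitution; the closure is irreversible and should outrun retro-aldol cleavage, and C10 keeps its configuration.

Step 15
Reactants: 22 cyclised tetracycle with C1=C2
Product: 23 saturated tetracycle with C1–H anti to the C10 oxygen (cis-fused dihydrobenzofuran)
Conditions: [Ir(cod)(PCy3)(py)]PF6 (10 mol %), H2 (1–5 bar), CH2Cl2, rt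
Reagents that add atoms: none
Why: Homogeneous hydrogenation of a hindered trisubstituted alkene with a cationic iridium catalyst; the C8 carbonyl and the C9 ether on the ring B face can bind the metal there, and addition from the other face would force a trans-fused dihydrobenzofuran, so hydrogen should enter C1 anti to the C10 oxygen; benzyl-type ethers and ketones are not reduced.

Step 16
Reactants: 23 saturated tetracycle (aryl methyl ketone); 24 4-methoxybenzaldehyde
Product: 26 (E)-chalcone with phenol methoxymethyl ether and C9 4-methoxybenzyl ether, via aldol adduct 25 (not isolated)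
Conditions: Ba(OH)2·8H2O, MeOH, rt to 40 °C
Reagents that add atoms: none
Why: Claisen–Schmidt condensation; the aryl methyl ketone is the most acidic and least hindered enolisable position and the aldehyde cannot enolise, and dehydration of the aldol by E1cB should give the more stable (E)-enone.

Step 17
Reactants: 26 protected (E)-chalcone
Product: 27 C9 alcohol (α-ketol) with phenol methoxymethyl ether
Conditions: DDQ (1.3 equiv), CH2Cl2/pH 7 buffer (10:1), 0 °C to rt
Reagents that add atoms: none
Why: Oxidative cleavage of the 4-methoxybenzyl ether through its benzylic oxocarbenium ion and hydrolysis; the electron-poor enone, the acetal and the ketones should not react under these conditions.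

Step 18
Reactants: 27 C9 alcohol (α-ketol)
Product: 28 8,9-dione with phenol methoxymethyl ether
Conditions: DMP (1.5 equiv), CH2Cl2, 0 °C to rt
Reagents that add atoms: none
Why: Dess–Martin oxidation of the secondary α-hydroxy ketone to the 1,2-dione; both C9 epimers converge, the dione has no enolisable neighbour and the phenol is still masked.

Step 19
Reactants: 28 8,9-dione with phenol methoxymethyl ether
Product: 29 target compound CNP0121765.1
Conditions: HCl (2 M aq.)/MeOH (1:5), rt
Reagents that add atoms: none
Why: Acid-catalysed cleavage of the aryl methoxymethyl acetal, the most acid-labile group because it is ortho to the carbonyl; short exposure at room temperature should leave the cyclopropyl dione intact and should not close the 2'-hydroxychalcone to a flavanone.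

## Compound list

1 | 1-(2,6-difluoro-4-methoxyphenyl)ethan-1-one | CC(=O)c1c(F)cc(OC)cc1F | starting material
2 | 1-(2-fluoro-6-hydroxy-4-methoxyphenyl)ethan-1-one | CC(=O)c1c(O)cc(OC)cc1F | intermediate
3 | 1-[2-fluoro-4-methoxy-6-(methoxymethoxy)phenyl]ethan-1-one | CC(=O)c1c(OCOC)cc(OC)cc1F | intermediate
4 | 1-[2-fluoro-4-methoxy-6-(methoxymethoxy)-3-(4,4,5,5-tetramethyl-1,3,2-dioxaborolan-2-yl)phenyl]ethan-1-one | CC(=O)c1c(OCOC)cc(OC)c(B2OC(C)(C)C(C)(C)O2)c1F | intermediate
5 | 2-methylcyclohex-2-en-1-one | CC1=CCCCC1=O | starting material
6 | (3R)-2,3-dimethylcyclohexan-1-one (mixture at C2) | O=C1CCC[C@@H](C)C1C | intermediate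
7 | (4R)-2-hydroxy-3,4-dimethylcyclohex-2-en-1-one (enol of the 1,2-dione) | CC1=C(O)C(=O)CC[C@H]1C | intermediate
8 | 2-chloro-N-methoxy-N-methylacetamide | CON(C)C(=O)CCl | starting material
9 | N-methoxy-2-[(4-methoxybenzyl)oxy]-N-methylacetamide | CON(C)C(=O)COCc1ccc(OC)cc1 | intermediate
10 | 3-methylbut-2-enal | CC(C)=CC=O | starting material
11 | 3-methylbut-2-enal (E)-4-methylbenzenesulfonylhydrazone | CC(C)=C/C=N/NS(=O)(=O)c1ccc(C)cc1 | intermediate
12 | 1-diazo-3-methylbut-2-ene | CC(C)=CC=[N+]=[N-] | intermediate
13 | 3,3-dimethylcyclopropene | CC1(C)C=C1 | intermediate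
14 | 1-lithio-3,3-dimethylcyclopropene | [Li]C1=CC1(C)C | intermediate
15 | 1-(3,3-dimethylcycloprop-1-en-1-yl)-2-[(4-methoxybenzyl)oxy]ethan-1-one | COc1ccc(COCC(=O)C2=CC2(C)C)cc1 | intermediate
16 | Michael adduct: ring A 1,2-dione with quaternary C5 bonded to C6 of the cis-disubstituted gem-dimethylcyclopropane, C7 bearing the (4-methoxybenzyloxy)acetyl group | COc1ccc(COCC(=O)[C@@H]2[C@@H](C2(C)C)[C@@]3(C)[C@H](C)CCC(=O)C3=O)cc1 | intermediate
17 | cis-fused ketol: C10–OH, C1 and C8 ketones, C9 4-methoxybenzyl ether, cyclopropane anti to the C5 methyl | O[C@]12C(OCc3ccc(OC)cc3)C(=O)[C@@H]4[C@@H](C4(C)C)[C@@]1(C)[C@H](C)CCC2=O | intermediate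
18 | C10 triethylsilyl ether of 17 | CC[Si](CC)(CC)O[C@]12C(OCc3ccc(OC)cc3)C(=O)[C@@H]4[C@@H](C4(C)C)[C@@]1(C)[C@H](C)CCC2=O | intermediate
19 | C1 enol triflate (C1=C2) of 18 | CC[Si](CC)(CC)O[C@]12C(OCc3ccc(OC)cc3)C(=O)[C@@H]4[C@@H](C4(C)C)[C@@]1(C)[C@H](C)CC=C2OS(=O)(=O)C(F)(F)F | intermediate
20 | C1-[3-acetyl-2-fluoro-6-methoxy-4-(methoxymethoxy)phenyl] alkene with C10 silyl ether | CC[Si](CC)(CC)O[C@]12C(OCc3ccc(OC)cc3)C(=O)[C@@H]4[C@@H](C4(C)C)[C@@]1(C)[C@H](C)CC=C2c1c(F)c(C(C)=O)c(OCOC)cc1OC | intermediate
21 | C10 tertiary alcohol from 20 (alkoxide in the flask) | O[C@]12C(OCc3ccc(OC)cc3)C(=O)[C@@H]4[C@@H](C4(C)C)[C@@]1(C)[C@H](C)CC=C2c1c(F)c(C(C)=O)c(OCOC)cc1OC | intermediate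
22 | cyclised tetracycle: dihydrobenzofuran closed at C10–O, C1=C2 alkene | CC(=O)c1c(OCOC)cc(OC)c2c1O[C@]13C(OCc4ccc(OC)cc4)C(=O)[C@@H]5[C@@H](C5(C)C)[C@@]1(C)[C@H](C)CC=C23 | intermediate
23 | saturated tetracycle, cis-fused dihydrobenzofuran, aryl methyl ketone | CC(=O)c1c(OCOC)cc(OC)c2c1O[C@]13C(OCc4ccc(OC)cc4)C(=O)[C@@H]5[C@@H](C5(C)C)[C@@]1(C)[C@H](C)CC[C@H]23 | intermediate
24 | 4-methoxybenzaldehyde | COc1ccc(C=O)cc1 | starting material
25 | aldol adduct: β-hydroxy ketone from 23 and 24 | COc1ccc(C(O)CC(=O)c2c(OCOC)cc(OC)c3c2O[C@]24C(OCc5ccc(OC)cc5)C(=O)[C@@H]6[C@@H](C6(C)C)[C@@]2(C)[C@H](C)CC[C@H]34)cc1 | intermediate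
26 | (E)-chalcone with phenol methoxymethyl ether and C9 4-methoxybenzyl ether | COc1ccc(/C=C/C(=O)c2c(OCOC)cc(OC)c3c2O[C@]24C(OCc5ccc(OC)cc5)C(=O)[C@@H]6[C@@H](C6(C)C)[C@@]2(C)[C@H](C)CC[C@H]34)cc1 | intermediate
27 | (E)-chalcone with C9 alcohol and phenol methoxymethyl ether | COc1ccc(/C=C/C(=O)c2c(OCOC)cc(OC)c3c2O[C@]24C(O)C(=O)[C@@H]5[C@@H](C5(C)C)[C@@]2(C)[C@H](C)CC[C@H]34)cc1 | intermediate
28 | (E)-chalcone 8,9-dione with phenol methoxymethyl ether | COc1ccc(/C=C/C(=O)c2c(OCOC)cc(OC)c3c2O[C@]24C(=O)C(=O)[C@@H]5[C@@H](C5(C)C)[C@@]2(C)[C@H](C)CC[C@H]34)cc1 | intermediate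
29 | CNP0121765.1 | COc1ccc(/C=C/C(=O)c2c(O)cc(OC)c3c2O[C@]24C(=O)C(=O)[C@@H]5[C@@H](C5(C)C)[C@@]2(C)[C@H](C)CC[C@H]34)cc1 | target

## Step count and least certain steps

Total step count: 19. Longest linear sequence: 13 steps (steps 7–19, from 10 to 29).

Step 10 (key step). The most likely failure is poor discrimination of the two cyclopropene faces, giving a mixture at C6/C7 relative to C5, because only the staggering in an open transition state separates them. Irreversible O-addition of the ambident enolate and amine-triggered oligomerisation of the strained ketone are the next risks. The fallback uses known chemistry and separates the C–C bond formation from the cyclopropane. It sets out from 7 and 9. Addition of ethynylmagnesium bromide to 9 gives 1-[(4-methoxybenzyl)oxy]but-3-yn-2-one F1. Amine-mediated Michael addition of 7 to F1 and aldol closure of the (Z)-enone give the ring B ene-ketol F2. Silylation (TESOTf, 2,6-lutidine) gives the C10 silyl ether F3. 1,3-Dipolar cycloaddition of 2-diazopropane across C6=C7 (carbon terminus at C6) gives the 1-pyrazoline F4, and photolysis at 350 nm expels N2 and closes the cyclopropane. The face is then set by the bicyclic enone; the axial silyloxy group on the upper face of ring B should send the dipole to the lower face, anti to the C5 methyl. The fallback returns to the route at 18.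

Step 3. Slow or incomplete borylation is likely, because the only C–H bonds available are each flanked by two substituents, and a second borylation can follow. The fallback sets out from 2. Bromination para to the free hydroxyl (NBS, MeCN, 0 °C) gives 1-(3-bromo-2-fluoro-6-hydroxy-4-methoxyphenyl)ethan-1-one F5. MOMCl/iPr2NEt gives the methoxymethyl ether F6. Miyaura borylation (Pd(dppf)Cl2, B2pin2, KOAc, dioxane, 90 °C) returns to the route at 4.

Step 14. Retro-aldol cleavage of C9–C10 from the tertiary alkoxide may compete with ring closure, because the C10 ketone that would be released is conjugated with the aryl-substituted alkene. The fallback takes C8 out of the ketone level for this step and sets out from 19. NaBH4 (MeOH, 0 °C) reduces the C8 ketone to the C8 alcohol enol triflate F7. Suzuki–Miyaura coupling with 4 gives the C8 alcohol C1-aryl alkene F8. TBAF closes the ether to the cyclised C8 alcohol F9. Dess–Martin oxidation of the C8 alcohol returns to the route at 22.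

Step 15. Hydrogen may be delivered to the wrong face of C1=C2, or the hindered alkene may not react, because an axial group sits on each face next to C1. The fallback starts from 22 and replaces the concerted metal-dihydride addition by a stepwise hydrogen-atom-transfer hydrogenation (Mn(dpm)3, PhSiH3, t-BuOOH, i-PrOH). A hydrogen atom adds to C2, and the tertiary benzylic C1 radical in the planar five-membered ring takes the second hydrogen so as to give the less strained cis-fused ring. It returns at 23 and makes no new compound (entry F0).

Step 16. The dihydrobenzofuran may open by E1cB, with loss of the aryloxide from C10 after enolisation of the C8 ketone toward C9 under the basic, equilibrating conditions; the condensation at the doubly ortho-substituted ketone may also be slow. The fallback sets out from 23. Kinetic deprotonation of the methyl ketone (LiN(SiMe3)2, THF, −78 °C) and addition to 24 give the aldol adduct 25, which is isolated. MsCl/Et3N converts it into the benzylic mesylate F10, which eliminates under the amine base and returns to the route at 26.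

## Further compounds

F1 | step 10 | 1-[(4-methoxybenzyl)oxy]but-3-yn-2-one | C#CC(=O)COCc1ccc(OC)cc1
F2 | step 10 | ring B ene-ketol: C6=C7 enone, C10–OH cis to the C5 methyl, C1 ketone, C9 4-methoxybenzyl ether | O[C@]12C(OCc3ccc(OC)cc3)C(=O)C=C[C@@]1(C)[C@H](C)CCC2=O
F3 | step 10 | C10 triethylsilyl ether of F2 | CC[Si](CC)(CC)O[C@]12C(OCc3ccc(OC)cc3)C(=O)C=C[C@@]1(C)[C@H](C)CCC2=O
F4 | step 10 | 1-pyrazoline from 2-diazopropane and F3 (CMe2 on C6, N on C7, both anti to the C5 methyl) | CC[Si](CC)(CC)O[C@]12C(OCc3ccc(OC)cc3)C(=O)[C@H]4N=NC(C)(C)[C@H]4[C@@]1(C)[C@H](C)CCC2=O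
F5 | step 3 | 1-(3-bromo-2-fluoro-6-hydroxy-4-methoxyphenyl)ethan-1-one | CC(=O)c1c(O)cc(OC)c(Br)c1F
F6 | step 3 | 1-[3-bromo-2-fluoro-4-methoxy-6-(methoxymethoxy)phenyl]ethan-1-one | CC(=O)c1c(OCOC)cc(OC)c(Br)c1F
F7 | step 14 | C8 alcohol of enol triflate 19 | CC[Si](CC)(CC)O[C@]12C(OCc3ccc(OC)cc3)C(O)[C@@H]4[C@@H](C4(C)C)[C@@]1(C)[C@H](C)CC=C2OS(=O)(=O)C(F)(F)F
F8 | step 14 | C8 alcohol of C1-aryl alkene 20 | CC[Si](CC)(CC)O[C@]12C(OCc3ccc(OC)cc3)C(O)[C@@H]4[C@@H](C4(C)C)[C@@]1(C)[C@H](C)CC=C2c1c(F)c(C(C)=O)c(OCOC)cc1OC
F9 | step 14 | C8 alcohol of cyclised tetracycle 22 | CC(=O)c1c(OCOC)cc(OC)c2c1O[C@]13C(OCc4ccc(OC)cc4)C(O)[C@@H]5[C@@H](C5(C)C)[C@@]1(C)[C@H](C)CC=C23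
F0 | step 15 | none | none
F10 | step 16 | benzylic mesylate of aldol adduct 25 | COc1ccc(C(OS(C)(=O)=O)CC(=O)c2c(OCOC)cc(OC)c3c2O[C@]24C(OCc5ccc(OC)cc5)C(=O)[C@@H]6[C@@H](C6(C)C)[C@@]2(C)[C@H](C)CC[C@H]34)cc1
A1 | alternative 1 | methyl 2-diazo-2-{8-acetyl-2-[(Z)-3,5-dimethylhexa-2,4-dien-2-yl]-5-methoxy-7-(methoxymethoxy)chroman-4-yl}acetate (2,4-cis) | CC(=O)c1c(OCOC)cc(OC)c2c1O[C@@H](/C(C)=C(C)\C=C(C)C)C[C@H]2C(=[N+]=[N-])C(=O)OC
A2 | alternative 1 | dihydrobenzofuran fused to cyclohexene ring A with C10 methyl ester and C5 isobutenyl group | CC(=O)c1c(OCOC)cc(OC)c2c1O[C@@]1(C(=O)OC)[C@@H]2CC=C(C)[C@]1(C)C=C(C)C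
A3 | alternative 2 | tetracyclic 2,2-dimethylcyclohept-3-enone (seven-membered ring C8, C11, C7, C6, C5, C10, C9) | CC(=O)c1c(O)cc(OC)c2c1O[C@]13CC(=O)C(C)(C)C=C[C@@]1(C)[C@H](C)CC[C@H]23
A4 | alternative 2 | cyclopropyl ketone with C9 methylene | CC(=O)c1c(O)cc(OC)c2c1O[C@]13CC(=O)[C@@H]4[C@@H](C4(C)C)[C@@]1(C)[C@H](C)CC[C@H]23
A5 | alternative 3 | 2,3-disubstituted 3-acylbenzofuran with 1,1-disubstituted alkene side chain | CC(=O)c1c(OCOC)cc(OC)c2c1oc(CC3(C)OCCO3)c2C(=O)C[C@@H](C)C(=C)CO[Si](C)(C)C(C)(C)C
A6 | alternative 3 | cis-fused dihydrobenzofuran with ring A C2 ketone | CC(=O)c1c(OCOC)cc(OC)c2c1O[C@@]1(CC3(C)OCCO3)[C@@H]2C(=O)C[C@@H](C)[C@]1(C)CO[Si](C)(C)C(C)(C)C
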